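(The earlier runs and the new flask are simulated on assumed constants, and the scatter is random.)

The peak of open intermediate in our flask cannot be read off, because no run at 0.20 mM of substrate carries 2.00 equiv of fresh partner; theta and beta bracket it from either side.

| flask | substrate | fresh partner | coupling partner | remark | time |
|---|---|---|---|---|---|
| theta | 0.20 mM | 1.3 equiv | 1 equiv | run made earlier |  |
| beta | 0.20 mM | 3 equiv | 1 equiv | run made earlier |  |
| delta | 0.30 mM | 2 equiv | 1 equiv | run made earlier |  |
| flask | 0.20 mM | 2.00 equiv | 1.00 equiv |  | 8.0 min |

| run | time / min | open intermediate / % | target / % |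
|---|---|---|---|
| theta | 0.167 | 7.5 | 0 |
| theta | 0.667 | 18.0 | 5.2 |
| theta | 2.50 | 18.4 | 17.1 |
| theta | 10.0 | 19.5 | 2.2 |
| beta | 0.167 | 7.2 | 0 |
| beta | 0.667 | 9.7 | 10.5 |
| beta | 2.50 | 4.4 | 16.9 |
| beta | 10.0 | 0.7 | 0.5 |
| delta | 0.167 | 11.1 | 1.6 |
| delta | 0.667 | 11.1 | 15.0 |
| delta | 2.50 | 6.2 | 20.8 |
| delta | 10.0 | 1.4 | 2.1 |

(scatter of a reading: 1 percentage point)

1. the best time, 8.0 min at the latest, for open intermediate
2. the amount of open intermediate, in percent of the substrate charged, at that time

In the first instants, at 0.167 min, theta holds 7.5% and beta 7.2%, the same within the scatter. Fresh partner therefore does not show in the making of open intermediate. Raising c(substrate) from 0.20 mM to 0.30 mM in delta multiplies that reading by 1.48, with both partners raised alongside.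

In the middle, at 0.667 min, beta holds twice the target of theta and less open intermediate, so fresh partner shows in the removal.

At the end, at 10.0 min, beta keeps 0.7% of open intermediate and 0.5% of target, so in beta open intermediate sits early. The highest readings are 19.5% in theta, at its last time, and 9.7% in beta, at 0.667 min, and we freeze their dependence on the charge:

n = 0.835

This is the power of the fresh-partner equivalents by which the highest reading of open intermediate falls, substrate and coupling partner held: the peak order, an apparent order, carrying the scatter of 1 percentage point. From beta, our own reckoning for the flask is: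

peak = 13.6%

Delta, charged with 2 equiv of fresh partner as our flask is though at 0.30 mM of substrate, reads level between 0.167 min and 0.667 min, so we commit to 0.667 min.

The forecast says 15.5% at 1 min: "Stepping through by hand, intermediate rises to about 15–16% near 1 min". That is higher than ours and later.

The flask gives 13.9% at 0.673 min, so the forecast's time stands 1.49 times too high while its amount falls within the tolerance.

    2 second intermediate → homo product (k = 48.0 L mol⁻¹ s⁻¹)
    fresh partner ⇌ dormant form (K = 1.10, k = 0.0810 s⁻¹)
    coupling partner + fresh partner → second intermediate (k = 43.0 L mol⁻¹ s⁻¹)
    open intermediate + second intermediate → target (k = 920 L mol⁻¹ s⁻¹)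
    substrate + coupling partner → open intermediate (k = 49.0 L mol⁻¹ s⁻¹)
    target → over-reaction product (k = 0.00710 s⁻¹)

In the flask at 0.0509 min, fresh partner enters dormant form 10 times as fast as it enters second intermediate, counting the forward step alone. At the best time the flask holds 40.9% of its fresh partner charge free, beside 0.185 mM of dormant form. Carrying the flask's peak through n = 0.835 to 5.00 equiv of fresh partner gives 6.47%, and that neighbour reaches 7.69%.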